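**Plan**

- Ring labels: A = ring with OH para to its ether oxygen and a bridge ortho to that oxygen; B = catechol-type ring (C4–OH next to C3–OAr); C = para-phenylene; D = meta-phenylene.
- Retrosynthetic cuts, in order: the two phenols are masked as O–CH3; the macrocycle is opened at the bond between the oxygen on C3 of ring B and C1 of ring C; the two CH2–CH2 bridges become stilbene C=C bonds; the ring A–O–ring D ether is cut last.
- Forward: rings C and D are joined by Wittig olefination, ring A by SNAr, ring B by a second Wittig olefination; the ring C bromide becomes a boronate; one hydrogenation saturates both bridges and frees the ring B phenol; the 18-membered ring, the only ring made, closes last; BBr3 frees both phenols.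
- Enabling feature: ring C is a 1,4-phenylene with only CH neighbours and no electron-withdrawing group, so its C1–O bond cannot come from SNAr. A B(OH)2 on C1 of ring C and the single free OH on C3 of ring B (next to C4–OMe) let copper join exactly these two atoms.
- Stereochemistry: the target has no stereocentre; stilbene geometry is not controlled because hydrogenation removes it.

Key step: step 11

Remark: both Wittig steps are expected to give E/Z mixtures, so compounds 5, 7, 13 and 14 are written without alkene descriptors.

**Route**

Step 1
Reactants: 1 4-bromobenzyl bromide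
Product: 2 (4-bromobenzyl)triphenylphosphonium bromide
Conditions: PPh3, toluene, reflux
Reagents that add atoms: triphenylphosphine, c1ccc(cc1)P(c1ccccc1)c1ccccc1
Why: SN2 quaternisation of the phosphine at the benzylic bromide should be clean, the aryl bromide being inert to a neutral phosphine without a metal.

Step 2
Reactants: 2 (4-bromobenzyl)triphenylphosphonium bromide; 3 3-hydroxybenzaldehyde
Product: 5 3-[2-(4-bromophenyl)ethenyl]phenol (E/Z mixture), via (4-bromobenzylidene)triphenylphosphorane 4 (not isolated)
Conditions: KOtBu (2.2 equiv), THF, 0 °C → rt; aq HCl work-up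
Reagents that add atoms: none
Why: Wittig olefination with a semi-stabilised benzylic ylide should tolerate the phenoxide formed by the extra equivalent of base, because a meta O⁻ is not conjugated with the formyl group.

Step 3
Reactants: 5 3-[2-(4-bromophenyl)ethenyl]phenol; 6 2-fluoro-5-methoxybenzaldehyde
Product: 7 2-{3-[2-(4-bromophenyl)ethenyl]phenoxy}-5-methoxybenzaldehyde (E/Z mixture)
Conditions: K2CO3, DMAc, 140 °C
Reagents that add atoms: none
Why: SNAr (addition–elimination) of the phenoxide at C2 of 6 should work because the ortho formyl group stabilises the Meisenheimer adduct and fluoride leaves, while the unactivated aryl bromide stays untouched without a metal.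

Step 4
Reactants: 8 isovanillin
Product: 9 3-(benzyloxy)-4-methoxybenzaldehyde
Conditions: BnBr, K2CO3, DMF, rt
Reagents that add atoms: benzyl bromide, BrCc1ccccc1
Why: Williamson etherification of the phenoxide with a benzylic bromide is routine and masks the ring B phenol with a group that hydrogenolysis removes later.

Step 5
Reactants: 9 3-(benzyloxy)-4-methoxybenzaldehyde
Product: 10 [3-(benzyloxy)-4-methoxyphenyl]methanol
Conditions: NaBH4, MeOH, 0 °C
Reagents that add atoms: none
Why: Borohydride reduction of an aromatic aldehyde gives the benzylic alcohol without touching either ether.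

Step 6
Reactants: 10 [3-(benzyloxy)-4-methoxyphenyl]methanol
Product: 11 [3-(benzyloxy)-4-methoxybenzyl]triphenylphosphonium bromide
Conditions: PPh3·HBr, MeCN, reflux
Reagents that add atoms: triphenylphosphine hydrobromide, [Br-].c1ccc(cc1)[PH+](c1ccccc1)c1ccccc1
Why: Acid-promoted ionisation of the benzylic alcohol, assisted by the para methoxy group, and capture by triphenylphosphine (direct phosphonium salt formation) should give the salt in one operation, with the benzyl ether surviving.

Step 7
Reactants: 11 [3-(benzyloxy)-4-methoxybenzyl]triphenylphosphonium bromide; 7 2-{3-[2-(4-bromophenyl)ethenyl]phenoxy}-5-methoxybenzaldehyde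
Product: 13 2-(benzyloxy)-4-[2-(2-{3-[2-(4-bromophenyl)ethenyl]phenoxy}-5-methoxyphenyl)ethenyl]-1-methoxybenzene (mixture of alkene isomers), via [3-(benzyloxy)-4-methoxybenzylidene]triphenylphosphorane 12 (not isolated)
Conditions: KOtBu, THF, 0 °C → rt
Reagents that add atoms: none
Why: A Wittig olefination of the non-enolisable aldehyde 7 should install the two carbons of the A–B bridge, and the isomer mixture converges on hydrogenation.

Step 8
Reactants: 13 bromo bis-stilbene benzyl ether
Product: 14 2-{4-[2-(3-{2-[2-(3-benzyloxy-4-methoxyphenyl)ethenyl]-4-methoxyphenoxy}phenyl)ethenyl]phenyl}-4,4,5,5-tetramethyl-1,3,2-dioxaborolane (mixture of alkene isomers)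
Conditions: B2pin2, PdCl2(dppf) (5 mol %), KOAc, 1,4-dioxane, 85 °C
Reagents that add atoms: bis(pinacolato)diboron, CC1(C)OB(OC1(C)C)B1OC(C)(C)C(C)(C)O1
Why: Miyaura borylation (oxidative addition of zerovalent palladium into C–Br, acetate-assisted transmetalation from the diboron, reductive elimination) should convert the aryl bromide into the pinacol boronate, since the weak base prevents Suzuki homocoupling and 1,2-diaryl alkenes are poor Heck acceptors.

Step 9
Reactants: 14 pinacol boronate bis-stilbene benzyl ether
Product: 15 2-methoxy-5-{2-[5-methoxy-2-(3-{2-[4-(4,4,5,5-tetramethyl-1,3,2-dioxaborolan-2-yl)phenyl]ethyl}phenoxy)phenyl]ethyl}phenol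
Conditions: H2 (1 atm), 10% Pd/C, EtOAc/MeOH, rt
Reagents that add atoms: none
Why: Heterogeneous catalytic hydrogenation should saturate both stilbene double bonds and cleave the benzyl ether by hydrogenolysis in one operation, aryl pinacol boronates and diaryl ethers being stable to these conditions.

Step 10
Reactants: 15 phenol pinacol boronate
Product: 16 {4-[2-(3-{2-[2-(3-hydroxy-4-methoxyphenyl)ethyl]-4-methoxyphenoxy}phenyl)ethyl]phenyl}boronic acid
Conditions: MeB(OH)2 (10 equiv), 0.1 M aq HCl/acetone, rt; then evaporation under reduced pressure
Reagents that add atoms: water, O; methylboronic acid, CB(O)O (the two B–OH groups of 16 come from this exchanging hydroxyl pool)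
Why: Acid-catalysed boronate transesterification to excess methylboronic acid, driven by evaporation of the volatile methyl pinacol boronate, should free the boronic acid without the periodate oxidant that would attack the guaiacol ring.

Step 11
Reactants: 16 seco boronic acid phenol
Product: 17 di-O-methyl dihydroptychantol A (18-membered macrocycle with OMe on ring A and on C4 of ring B)
Conditions: Cu(OAc)2 (2 equiv), Et3N (5 equiv), powdered 4 Å MS, CH2Cl2, dry air, rt; 16 added by syringe pump to a final concentration of about 1 mM
Reagents that add atoms: none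
Why: Transmetalation moves the ring C aryl group from boron to Cu(OAc)2, the ring B phenoxide generated by triethylamine binds the same copper centre, oxidation by a second divalent copper (or O2) gives an aryl trivalent copper phenoxide, and C–O reductive elimination forms the ether. The closest known reaction type is the Chan–Lam O-arylation of phenols with arylboronic acids at room temperature, which has been applied to macrocyclic diaryl ether closures. The one ring formed is the 18-membered macrocycle, closed end to end by joining the oxygen on C3 of ring B to C1 of ring C through a transient copper-containing large ring, with both ethylene bridges and the ring A–O–ring D ether already in place. No stereocentre is created. The step needs ring closure to outrun oligomerisation, and C–O coupling to outrun protodeboronation, oxidative hydroxylation and biaryl homocoupling: slow addition at high dilution favours cyclisation, the meta linkages of rings B and D with the flexible CH2–CH2 bridges let the chain fold without strain, and molecular sieves keep water from the boronic acid. Site selectivity is fixed by the substrate, because boron marks the only carbon of ring C that can couple and there is a single free OH.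

Step 12
Reactants: 17 di-O-methyl dihydroptychantol A
Product: 18 dihydroptychantol A
Conditions: BBr3 (excess), CH2Cl2, −78 °C → rt; then H2O
Reagents that add atoms: none
Why: Lewis acid-mediated demethylation (boron coordination to the methoxy oxygen, then bromide attack on CH3) should cleave both aryl methyl ethers while the two diaryl ether links, which offer no sp3 carbon for bromide attack, stay intact.

**Compound list**

1 | 4-bromobenzyl bromide | BrCc1ccc(Br)cc1 | starting material
2 | (4-bromobenzyl)triphenylphosphonium bromide | [Br-].Brc1ccc(C[P+](c2ccccc2)(c2ccccc2)c2ccccc2)cc1 | intermediate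
3 | 3-hydroxybenzaldehyde | O=Cc1cccc(O)c1 | starting material
4 | (4-bromobenzylidene)triphenylphosphorane | Brc1ccc(C=P(c2ccccc2)(c2ccccc2)c2ccccc2)cc1 | intermediate
5 | 3-[2-(4-bromophenyl)ethenyl]phenol (E/Z mixture) | Oc1cccc(C=Cc2ccc(Br)cc2)c1 | intermediate
6 | 2-fluoro-5-methoxybenzaldehyde | COc1ccc(F)c(C=O)c1 | starting material
7 | 2-{3-[2-(4-bromophenyl)ethenyl]phenoxy}-5-methoxybenzaldehyde (E/Z mixture) | COc1ccc(Oc2cccc(C=Cc3ccc(Br)cc3)c2)c(C=O)c1 | intermediate
8 | isovanillin (3-hydroxy-4-methoxybenzaldehyde) | COc1ccc(C=O)cc1O | starting material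
9 | 3-(benzyloxy)-4-methoxybenzaldehyde | COc1ccc(C=O)cc1OCc1ccccc1 | intermediate
10 | [3-(benzyloxy)-4-methoxyphenyl]methanol | COc1ccc(CO)cc1OCc1ccccc1 | intermediate
11 | [3-(benzyloxy)-4-methoxybenzyl]triphenylphosphonium bromide | [Br-].COc1ccc(C[P+](c2ccccc2)(c2ccccc2)c2ccccc2)cc1OCc1ccccc1 | intermediate
12 | [3-(benzyloxy)-4-methoxybenzylidene]triphenylphosphorane | COc1ccc(C=P(c2ccccc2)(c2ccccc2)c2ccccc2)cc1OCc1ccccc1 | intermediate
13 | 2-(benzyloxy)-4-[2-(2-{3-[2-(4-bromophenyl)ethenyl]phenoxy}-5-methoxyphenyl)ethenyl]-1-methoxybenzene (alkene isomer mixture) | COc1ccc(Oc2cccc(C=Cc3ccc(Br)cc3)c2)c(C=Cc2ccc(OC)c(OCc3ccccc3)c2)c1 | intermediate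
14 | 2-{4-[2-(3-{2-[2-(3-benzyloxy-4-methoxyphenyl)ethenyl]-4-methoxyphenoxy}phenyl)ethenyl]phenyl}-4,4,5,5-tetramethyl-1,3,2-dioxaborolane (alkene isomer mixture) | COc1ccc(Oc2cccc(C=Cc3ccc(cc3)B3OC(C)(C)C(C)(C)O3)c2)c(C=Cc2ccc(OC)c(OCc3ccccc3)c2)c1 | intermediate
15 | 2-methoxy-5-{2-[5-methoxy-2-(3-{2-[4-(4,4,5,5-tetramethyl-1,3,2-dioxaborolan-2-yl)phenyl]ethyl}phenoxy)phenyl]ethyl}phenol | COc1ccc(Oc2cccc(CCc3ccc(cc3)B3OC(C)(C)C(C)(C)O3)c2)c(CCc2ccc(OC)c(O)c2)c1 | intermediate
16 | {4-[2-(3-{2-[2-(3-hydroxy-4-methoxyphenyl)ethyl]-4-methoxyphenoxy}phenyl)ethyl]phenyl}boronic acid | COc1ccc(Oc2cccc(CCc3ccc(cc3)B(O)O)c2)c(CCc2ccc(OC)c(O)c2)c1 | intermediate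
17 | di-O-methyl dihydroptychantol A (macrocyclic bis(bibenzyl) dimethyl ether) | COc1ccc2c(c1)CCc1ccc(OC)c(c1)Oc1ccc(cc1)CCc1cccc(c1)O2 | intermediate
18 | dihydroptychantol A | Oc1ccc2c(c1)CCc1ccc(O)c(c1)Oc1ccc(cc1)CCc1cccc(c1)O2 | target

**Step count**

Total: 12 steps. Longest linear sequence: 9 steps (1, 2, 3, 7, 8, 9, 10, 11, 12 from 4-bromobenzyl bromide; the isovanillin branch 4, 5, 6, 7–12 is equally long).

**Steps most likely to fail**

Step 11. Intermolecular coupling to oligomers, protodeboronation and copper-mediated hydroxylation of the boronic acid may outrun the closure of the large ring. The fallback forms the same O–C bond from an aryl bromide by a monovalent copper pathway. It sets out from bromide 13. Diimide reduction (TsNHNH2, NaOAc, THF/H2O, reflux) should saturate both alkenes while keeping the C–Br and O–benzyl bonds, giving 2-(benzyloxy)-4-[2-(2-{3-[2-(4-bromophenyl)ethyl]phenoxy}-5-methoxyphenyl)ethyl]-1-methoxybenzene F1. BCl3 with pentamethylbenzene in CH2Cl2 at −78 °C should then remove the benzyl group selectively, giving 5-[2-(2-{3-[2-(4-bromophenyl)ethyl]phenoxy}-5-methoxyphenyl)ethyl]-2-methoxyphenol F2. An intramolecular Ullmann ether condensation (CuI, N,N-dimethylglycine, Cs2CO3, 1,4-dioxane, 105 °C, high dilution) closes the ring, and the route is rejoined at 17.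

Step 10. The pinacol exchange may stall at equilibrium, or the boronic acid may be lost by protodeboronation and dehydration to boroxine mixtures during evaporation. The fallback removes pinacol through a fluoride adduct instead of transesterification. It sets out from 15. KHF2 in MeOH/H2O should give potassium trifluoro{4-[2-(3-{2-[2-(3-hydroxy-4-methoxyphenyl)ethyl]-4-methoxyphenoxy}phenyl)ethyl]phenyl}borate F3, from which pinacol is removed by repeated evaporation and trituration. Hydrolysis with TMSCl and water in MeCN then gives the boronic acid, and the route is rejoined at 16.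

Step 3. Substitution at a fluoride that lies para to a donating methoxy group may be slow, and the formyl group may degrade at the temperature needed. The fallback uses a nitrile as the activating group and restores the aldehyde afterwards. It sets out from 5. SNAr with 2-fluoro-5-methoxybenzonitrile (K2CO3, DMSO, 100 °C) should give 2-{3-[2-(4-bromophenyl)ethenyl]phenoxy}-5-methoxybenzonitrile F4. Partial reduction with DIBAL-H (toluene, −78 °C, then aq HCl) converts the nitrile into the aldehyde, and the route is rejoined at 7.

**Further compounds**

F1 | step 11 | 2-(benzyloxy)-4-[2-(2-{3-[2-(4-bromophenyl)ethyl]phenoxy}-5-methoxyphenyl)ethyl]-1-methoxybenzene | COc1ccc(Oc2cccc(CCc3ccc(Br)cc3)c2)c(CCc2ccc(OC)c(OCc3ccccc3)c2)c1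
F2 | step 11 | 5-[2-(2-{3-[2-(4-bromophenyl)ethyl]phenoxy}-5-methoxyphenyl)ethyl]-2-methoxyphenol | COc1ccc(Oc2cccc(CCc3ccc(Br)cc3)c2)c(CCc2ccc(OC)c(O)c2)c1
F3 | step 10 | potassium trifluoro{4-[2-(3-{2-[2-(3-hydroxy-4-methoxyphenyl)ethyl]-4-methoxyphenoxy}phenyl)ethyl]phenyl}borate | [K+].COc1ccc(Oc2cccc(CCc3ccc(cc3)[B-](F)(F)F)c2)c(CCc2ccc(OC)c(O)c2)c1
F4 | step 3 | 2-{3-[2-(4-bromophenyl)ethenyl]phenoxy}-5-methoxybenzonitrile (E/Z mixture) | COc1ccc(Oc2cccc(C=Cc3ccc(Br)cc3)c2)c(C#N)c1
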